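Everything rests on cutting ring A between the CH2 group that adjoins the carbinol carbon and the ring carbon that carries the exocyclic methylene. Since that carbon is bonded to the spiro carbon, it can start as the inner carbon of an ethynyl group on a quaternary carbon of a ketal-protected, still symmetric ring B. One radical step then closes ring A (6-exo-dig) and leaves the methylene. The precursor is an acyclic primary iodide carrying the silylated anti-bromohydrin (cis once cyclised), the CMe2 group and the ethynyl-bearing quaternary carbon. Afterwards ring B is desymmetrised, which fixes the spiro centre, and converted into the chloromethyl ketol.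

Key step: step 10

Assumption: in the spiro ketone, ring B is taken as a chair locked with the CMe2 carbon equatorial and the methylene-bearing carbon axial, because the other chair would hold a methyl group over ring B; steps 12 to 14 are planned on this basis.

Step 1
Reactants: 1 1,4-dioxaspiro[4.5]decane-8-carbaldehyde; 2 3-methylbut-2-en-1-ol
Product: 5 8-(2-methylbut-3-en-2-yl)-1,4-dioxaspiro[4.5]decane-8-carbaldehyde, via diprenyl acetal 3 (not isolated), via prenyl enol ether 4 (not isolated)
Conditions: 2 (3 equiv), pyridinium p-toluenesulfonate (5 mol %), xylenes, 140 °C, Dean–Stark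
Reagents that add atoms: none
Why: Acid-catalysed acetal formation and loss of one prenol give the prenyl enol ether, whose thermal Claisen rearrangement joins the ring carbon to the dimethyl-substituted allyl terminus and so forms both quaternary carbons at once; no stereocentre arises because ring B is symmetric.

Step 2
Reactants: 5 8-(2-methylbut-3-en-2-yl)-1,4-dioxaspiro[4.5]decane-8-carbaldehyde
Product: 7 trimethyl{[8-(2-methylbut-3-en-2-yl)-1,4-dioxaspiro[4.5]decan-8-yl]ethynyl}silane, via terminal alkyne 6 (not isolated)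
Conditions: Me3SiCHN2, n-BuLi, THF, −78→0 °C; then n-BuLi, −78 °C; Me3SiCl, −78 °C→rt
Reagents that add atoms: trimethylsilyldiazomethane C[Si](C)(C)C=[N+]=[N-]; chlorotrimethylsilane C[Si](C)(C)Cl
Why: Colvin rearrangement: the lithiated diazo compound adds to the non-enolisable neopentyl aldehyde, silanolate and nitrogen are lost and the alkylidene carbene shifts hydrogen to give the alkyne, whose lithium acetylide is silylated in the same flask so that the triple bond is masked during step 3.

Step 3
Reactants: 7 trimethyl{[8-(2-methylbut-3-en-2-yl)-1,4-dioxaspiro[4.5]decan-8-yl]ethynyl}silane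
Product: 9 3-(8-ethynyl-1,4-dioxaspiro[4.5]decan-8-yl)-3-methylbutan-1-ol, via alkylborane 8 (not isolated)
Conditions: 9-borabicyclo[3.3.1]nonane (9-BBN), THF, 0 °C→rt; then NaOH, H2O2, MeOH/H2O, 0 °C→rt
Reagents that add atoms: hydrogen peroxide OO
Why: Anti-Markovnikov hydroboration–oxidation: the bulky borane takes only the monosubstituted alkene because the silyl-capped alkyne on a quaternary carbon is inert, oxidation proceeds with retention to the primary alcohol, and the methanolic hydroxide of the work-up cleaves the alkynyl C–Si bond.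

Step 4
Reactants: 9 3-(8-ethynyl-1,4-dioxaspiro[4.5]decan-8-yl)-3-methylbutan-1-ol
Product: 10 3-(8-ethynyl-1,4-dioxaspiro[4.5]decan-8-yl)-3-methylbutanal
Conditions: Dess–Martin periodinane, NaHCO3, CH2Cl2, 0 °C→rt
Reagents that add atoms: none
Why: Dess–Martin oxidation of a primary alcohol stops cleanly at the aldehyde under buffered conditions that leave the ketal and the terminal alkyne untouched.

Step 5
Reactants: 10 3-(8-ethynyl-1,4-dioxaspiro[4.5]decan-8-yl)-3-methylbutanal
Product: 11 (2R)-2-bromo-3-(8-ethynyl-1,4-dioxaspiro[4.5]decan-8-yl)-3-methylbutanal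
Conditions: (2S,5S)-2,5-diphenylpyrrolidine (20 mol %), PhCO2H (20 mol %), 4,4-dibromo-2,6-di-tert-butylcyclohexa-2,5-dienone, CH2Cl2/pentane, −40 °C; cold filtration through silica, used at once
Reagents that add atoms: 4,4-dibromo-2,6-di-tert-butylcyclohexa-2,5-dien-1-one CC(C)(C)C1=CC(Br)(Br)C=C(C(C)(C)C)C1=O
Why: Organocatalytic enamine α-bromination of an aldehyde: the C2-symmetric amine forms the E-enamine, the phenyl group next to the nucleophilic carbon shields one face and bromine is delivered to the other, which should set the (R) configuration, while the quaternary neighbour disfavours a second bromination.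

Step 6
Reactants: 11 (2R)-2-bromo-3-(8-ethynyl-1,4-dioxaspiro[4.5]decan-8-yl)-3-methylbutanal; 12 vinylmagnesium bromide
Product: 13 (3S,4R)-4-bromo-5-(8-ethynyl-1,4-dioxaspiro[4.5]decan-8-yl)-5-methylhex-1-en-3-ol
Conditions: 12 (2.5 equiv), THF, −78 °C; AcOH, −78 °C
Reagents that add atoms: none
Why: Grignard 1,2-addition to an α-bromo aldehyde under Cornforth (polar Felkin–Anh) control, with the nucleophile passing the α-hydrogen and not the tertiary alkyl group, should give the anti-bromohydrin and so the (3S) carbinol, and the cold acidic quench prevents the magnesium alkoxide from closing to an epoxide.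

Step 7
Reactants: 13 (3S,4R)-4-bromo-5-(8-ethynyl-1,4-dioxaspiro[4.5]decan-8-yl)-5-methylhex-1-en-3-ol
Product: 14 (3S,4R)-4-bromo-3-(tert-butyldimethylsilyloxy)-5-(8-ethynyl-1,4-dioxaspiro[4.5]decan-8-yl)-5-methylhex-1-ene
Conditions: t-BuMe2SiOTf, 2,6-lutidine, CH2Cl2, −78→0 °C
Reagents that add atoms: tert-butyldimethylsilyl trifluoromethanesulfonate CC(C)(C)[Si](C)(C)OS(=O)(=O)C(F)(F)F
Why: Silylation with the silyl triflate and a hindered pyridine base protects the crowded secondary alcohol without epoxide formation from the bromohydrin, and neither stereocentre is touched.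

Step 8
Reactants: 14 (3S,4R)-4-bromo-3-(tert-butyldimethylsilyloxy)-5-(8-ethynyl-1,4-dioxaspiro[4.5]decan-8-yl)-5-methylhex-1-ene
Product: 17 (2S,3R)-3-bromo-2-(tert-butyldimethylsilyloxy)-4-(8-ethynyl-1,4-dioxaspiro[4.5]decan-8-yl)-4-methylpentan-1-ol, via ozonide 15 (not isolated), via silyloxy aldehyde 16 (not isolated)
Conditions: O3, CH2Cl2, −78 °C (Sudan Red 7B end point); then NaBH4, MeOH, −78→0 °C
Reagents that add atoms: ozone [O-][O+]=O
Why: Ozonolysis with reductive work-up: the monosubstituted alkene reacts with ozone far faster than the terminal alkyne when the ozone is titrated to an indicator end point, and NaBH4 reduces the ozonide through the aldehyde directly to the primary alcohol at low temperature, so that the β-bromo aldehyde has no time to eliminate.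

Step 9
Reactants: 17 (2S,3R)-3-bromo-2-(tert-butyldimethylsilyloxy)-4-(8-ethynyl-1,4-dioxaspiro[4.5]decan-8-yl)-4-methylpentan-1-ol
Product: 18 tert-butyl{[(2R,3R)-3-bromo-4-(8-ethynyl-1,4-dioxaspiro[4.5]decan-8-yl)-1-iodo-4-methylpentan-2-yl]oxy}dimethylsilane
Conditions: I2, PPh3, imidazole, CH2Cl2, 0 °C→rt
Reagents that add atoms: iodine II
Why: Garegg–Samuelsson (Appel-type) iodination converts the primary alcohol into the iodide by displacement of the oxyphosphonium group at the unhindered CH2, leaving the neopentyl-type secondary bromide and both stereocentres untouched (the descriptor at the carbinol carbon changes only because iodine alters the priorities).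

Step 10
Reactants: 18 tert-butyl{[(2R,3R)-3-bromo-4-(8-ethynyl-1,4-dioxaspiro[4.5]decan-8-yl)-1-iodo-4-methylpentan-2-yl]oxy}dimethylsilane
Product: 19 ethylene ketal of (8R,9S)-8-bromo-9-(tert-butyldimethylsilyloxy)-7,7-dimethyl-11-methylidenespiro[5.5]undecan-3-one
Conditions: (Me3Si)3SiH (1.2 equiv, slow addition), Et3B (0.2 equiv), air, toluene (0.01 M), rt
Reagents that add atoms: none
Why: Ethyl radicals from Et3B and oxygen start a chain in which the silyl radical abstracts iodine from 18, the primary radical adds to the inner carbon of the ethynyl group, and the σ-vinyl radical takes hydrogen from (Me3Si)3SiH to leave the exocyclic methylene. The closest known reaction type is the tris(trimethylsilyl)silane-mediated exo-dig cyclisation of alkyl iodides onto alkynes. Ring A, a six-membered carbocycle, closes in the 6-exo-dig mode through a chair-like transition state that the CMe2 group and the quaternary carbon hold folded. No stereocentre is formed: the two ring A centres are already present, lie outside the radical site and cannot epimerise, and the spiro carbon is not yet stereogenic because ring B is symmetric. The step needs iodine abstraction in preference to abstraction of the hindered secondary bromine and to silyl addition to the alkyne, exo in preference to endo attack, and ring closure in preference to hydrogen transfer; the much faster iodine abstraction, the linear alkyne geometry with double gem-disubstitution of the chain, and slow addition of the silane at high dilution should secure these. The radical is not β to bromine and a β-silyloxy group does not fragment, so both substituents stay in place.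

Step 11
Reactants: 19 ethylene ketal of (8R,9S)-8-bromo-9-(tert-butyldimethylsilyloxy)-7,7-dimethyl-11-methylidenespiro[5.5]undecan-3-one
Product: 20 (8R,9S)-8-bromo-9-(tert-butyldimethylsilyloxy)-7,7-dimethyl-11-methylidenespiro[5.5]undecan-3-one
Conditions: pyridinium p-toluenesulfonate, acetone/H2O (10:1), 55 °C
Reagents that add atoms: water O
Why: Acid-catalysed ketal hydrolysis with a mild pyridinium acid frees the ring B ketone while the secondary silyl ether, the bromide and the exocyclic alkene persist.

Step 12
Reactants: 20 (8R,9S)-8-bromo-9-(tert-butyldimethylsilyloxy)-7,7-dimethyl-11-methylidenespiro[5.5]undecan-3-one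
Product: 22 (6R,8R,9S)-8-bromo-9-(tert-butyldimethylsilyloxy)-7,7-dimethyl-11-methylidene-3-(triethylsilyloxy)spiro[5.5]undec-2-ene, via lithium enolate 21 (not isolated)
Conditions: (S,S)-bis(1-phenylethyl)amine hydrochloride, n-BuLi (2 equiv), THF, −78 °C; then Et3SiCl, −78→0 °C
Reagents that add atoms: chlorotriethylsilane CC[Si](Cl)(CC)CC
Why: Enantiotopic-group-selective deprotonation with a chiral lithium amide, applied here to two diastereotopic α-methylene groups: in the locked chair only the two axial α-hydrogens can be removed and the C2-symmetric amide chooses between them, which fixes the spiro stereocentre; the amide enantiomer is chosen by analogy with the desymmetrisation of 4-tert-butylcyclohexanone, the CMe2 carbon taking the place of the equatorial tert-butyl group.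

Step 13
Reactants: 22 (6R,8R,9S)-8-bromo-9-(tert-butyldimethylsilyloxy)-7,7-dimethyl-11-methylidene-3-(triethylsilyloxy)spiro[5.5]undec-2-ene
Product: 24 (2R,6R,8R,9S)-8-bromo-9-(tert-butyldimethylsilyloxy)-7,7-dimethyl-11-methylidene-2-(triethylsilyloxy)spiro[5.5]undecan-3-one, via silyloxy epoxide 23 (not isolated)
Conditions: mCPBA (1.05 equiv), hexane/CH2Cl2, −20→0 °C
Reagents that add atoms: 3-chloroperoxybenzoic acid OOC(=O)c1cccc(Cl)c1
Why: Rubottom oxidation: the peracid epoxidises the electron-rich silyl enol ether much faster than the hindered 1,1-disubstituted alkene of ring A, from the face anti to the axial ring A carbon, and the silyloxy epoxide opens with 1,4-silyl shift to the α-silyloxy ketone, whose new carbinol centre is only a relay that step 16 removes.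

Step 14
Reactants: 24 (2R,6R,8R,9S)-8-bromo-9-(tert-butyldimethylsilyloxy)-7,7-dimethyl-11-methylidene-2-(triethylsilyloxy)spiro[5.5]undecan-3-one
Product: 25 spiro-epoxide of 24 (oxirane spiro-fused at ring B C3 in place of the carbonyl group, oxirane oxygen axial and on the same face of ring B as the CMe2 carbon and the triethylsilyloxy group)
Conditions: Me3S(O)I, NaH, DMSO, rt (ylide preformed); then 24 in THF, rt
Reagents that add atoms: trimethylsulfoxonium iodide C[S+](C)(C)=O.[I-]
Why: Corey–Chaykovsky epoxidation with the sulfoxonium ylide: betaine formation is reversible, so the new C–C bond ends equatorial and the oxirane oxygen axial, which in the locked ring B chair is the face syn to the CMe2 carbon and corresponds to the configuration of the tertiary carbinol of the target.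

Step 15
Reactants: 25 spiro-epoxide of 24
Product: 26 epoxy alcohol (25 with the triethylsilyl group replaced by hydrogen; ring A silyl ether retained)
Conditions: HF·pyridine, pyridine, THF, 0 °C
Reagents that add atoms: none
Why: Buffered HF·pyridine cleaves the triethylsilyl ether much faster than the hindered secondary tert-butyldimethylsilyl ether and does not open the oxirane under these conditions.

Step 16
Reactants: 26 epoxy alcohol
Product: 27 α-keto spiro-epoxide (ring B C2 ketone next to the C3 spiro-oxirane, oxirane oxygen cis to the CMe2 carbon; ring A as in 20)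
Conditions: Dess–Martin periodinane, NaHCO3, CH2Cl2, 0 °C→rt
Reagents that add atoms: none
Why: Dess–Martin oxidation of the secondary alcohol gives the ketone under neutral conditions, erases the relay stereocentre and leaves the α-keto spiro-epoxide intact.

Step 17
Reactants: 27 α-keto spiro-epoxide
Product: 28 (3S,6R,8R,9S)-8-bromo-9-(tert-butyldimethylsilyloxy)-3-(chloromethyl)-3-hydroxy-7,7-dimethyl-11-methylidenespiro[5.5]undecan-2-one
Conditions: LiCl, AcOH, THF, rt
Reagents that add atoms: lithium chloride [Li+].[Cl-]
Why: Halide opening of an epoxide with LiCl and acetic acid: chloride attacks in SN2 fashion at the CH2 carbon, since the other oxirane carbon is fully substituted and α to the carbonyl, so the C–O bond at the tertiary centre is not broken and its configuration is kept.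

Step 18
Reactants: 28 (3S,6R,8R,9S)-8-bromo-9-(tert-butyldimethylsilyloxy)-3-(chloromethyl)-3-hydroxy-7,7-dimethyl-11-methylidenespiro[5.5]undecan-2-one
Product: 29 (3S,6R,8R,9S)-8-bromo-3-(chloromethyl)-3,9-dihydroxy-7,7-dimethyl-11-methylidenespiro[5.5]undecan-2-one (CNP0273087.1)
Conditions: HF (48 % aq.), MeCN, 0 °C→rt
Reagents that add atoms: none
Why: Acidic fluoride desilylation frees the ring A alcohol without base, which would close the chlorohydrin to the epoxide, and the cis arrangement of bromine and hydroxyl in ring A cannot form an epoxide, so the target should result with all four stereocentres intact.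

Compound list
1 | 1,4-dioxaspiro[4.5]decane-8-carbaldehyde | O=CC1CCC2(CC1)OCCO2 | starting material
2 | 3-methylbut-2-en-1-ol (prenol) | CC(C)=CCO | starting material
3 | 8-[bis(3-methylbut-2-enyloxy)methyl]-1,4-dioxaspiro[4.5]decane (diprenyl acetal) | CC(C)=CCOC(OCC=C(C)C)C1CCC2(CC1)OCCO2 | intermediate
4 | 8-[(3-methylbut-2-enyloxy)methylidene]-1,4-dioxaspiro[4.5]decane (prenyl enol ether) | CC(C)=CCOC=C1CCC2(CC1)OCCO2 | intermediate
5 | 8-(2-methylbut-3-en-2-yl)-1,4-dioxaspiro[4.5]decane-8-carbaldehyde | C=CC(C)(C)C1(C=O)CCC2(CC1)OCCO2 | intermediate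
6 | 8-ethynyl-8-(2-methylbut-3-en-2-yl)-1,4-dioxaspiro[4.5]decane | C=CC(C)(C)C1(C#C)CCC2(CC1)OCCO2 | intermediate
7 | trimethyl{[8-(2-methylbut-3-en-2-yl)-1,4-dioxaspiro[4.5]decan-8-yl]ethynyl}silane | C=CC(C)(C)C1(C#C[Si](C)(C)C)CCC2(CC1)OCCO2 | intermediate
8 | 9-{3-methyl-3-[8-(trimethylsilylethynyl)-1,4-dioxaspiro[4.5]decan-8-yl]butyl}-9-borabicyclo[3.3.1]nonane | C[Si](C)(C)C#CC1(CCC2(CC1)OCCO2)C(C)(C)CCB1C2CCCC1CCC2 | intermediate
9 | 3-(8-ethynyl-1,4-dioxaspiro[4.5]decan-8-yl)-3-methylbutan-1-ol | C#CC1(CCC2(CC1)OCCO2)C(C)(C)CCO | intermediate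
10 | 3-(8-ethynyl-1,4-dioxaspiro[4.5]decan-8-yl)-3-methylbutanal | C#CC1(CCC2(CC1)OCCO2)C(C)(C)CC=O | intermediate
11 | (2R)-2-bromo-3-(8-ethynyl-1,4-dioxaspiro[4.5]decan-8-yl)-3-methylbutanal | O=C[C@H](Br)C(C)(C)C1(C#C)CCC2(CC1)OCCO2 | intermediate
12 | vinylmagnesium bromide | C=C[Mg]Br | starting material
13 | (3S,4R)-4-bromo-5-(8-ethynyl-1,4-dioxaspiro[4.5]decan-8-yl)-5-methylhex-1-en-3-ol (anti-bromohydrin) | C=C[C@H](O)[C@H](Br)C(C)(C)C1(C#C)CCC2(CC1)OCCO2 | intermediate
14 | (3S,4R)-4-bromo-3-(tert-butyldimethylsilyloxy)-5-(8-ethynyl-1,4-dioxaspiro[4.5]decan-8-yl)-5-methylhex-1-ene | C=C[C@H](O[Si](C)(C)C(C)(C)C)[C@H](Br)C(C)(C)C1(C#C)CCC2(CC1)OCCO2 | intermediate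
15 | ozonide of 14 (1,2,4-trioxolane on the former vinyl group, mixture at the trioxolane carbon) | C1OC(OO1)[C@H](O[Si](C)(C)C(C)(C)C)[C@H](Br)C(C)(C)C1(C#C)CCC2(CC1)OCCO2 | intermediate
16 | (2S,3R)-3-bromo-2-(tert-butyldimethylsilyloxy)-4-(8-ethynyl-1,4-dioxaspiro[4.5]decan-8-yl)-4-methylpentanal | O=C[C@H](O[Si](C)(C)C(C)(C)C)[C@H](Br)C(C)(C)C1(C#C)CCC2(CC1)OCCO2 | intermediate
17 | (2S,3R)-3-bromo-2-(tert-butyldimethylsilyloxy)-4-(8-ethynyl-1,4-dioxaspiro[4.5]decan-8-yl)-4-methylpentan-1-ol | OC[C@H](O[Si](C)(C)C(C)(C)C)[C@H](Br)C(C)(C)C1(C#C)CCC2(CC1)OCCO2 | intermediate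
18 | tert-butyl{[(2R,3R)-3-bromo-4-(8-ethynyl-1,4-dioxaspiro[4.5]decan-8-yl)-1-iodo-4-methylpentan-2-yl]oxy}dimethylsilane (key-step precursor) | IC[C@H](O[Si](C)(C)C(C)(C)C)[C@H](Br)C(C)(C)C1(C#C)CCC2(OCCO2)CC1 | intermediate
19 | ethylene ketal of (8R,9S)-8-bromo-9-(tert-butyldimethylsilyloxy)-7,7-dimethyl-11-methylidenespiro[5.5]undecan-3-one (key-step product, bromine and silyloxy cis) | C=C1C[C@H](O[Si](C)(C)C(C)(C)C)[C@H](Br)C(C)(C)C12CCC3(OCCO3)CC2 | intermediate
20 | (8R,9S)-8-bromo-9-(tert-butyldimethylsilyloxy)-7,7-dimethyl-11-methylidenespiro[5.5]undecan-3-one | C=C1C[C@H](O[Si](C)(C)C(C)(C)C)[C@H](Br)C(C)(C)C12CCC(=O)CC2 | intermediate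
21 | lithium enolate of 20 (enolate double bond C2=C3, spiro carbon R) | C=C1C[C@H](O[Si](C)(C)C(C)(C)C)[C@H](Br)C(C)(C)[C@@]12CCC(O[Li])=CC2 | intermediate
22 | (6R,8R,9S)-8-bromo-9-(tert-butyldimethylsilyloxy)-7,7-dimethyl-11-methylidene-3-(triethylsilyloxy)spiro[5.5]undec-2-ene | C=C1C[C@H](O[Si](C)(C)C(C)(C)C)[C@H](Br)C(C)(C)[C@@]12CCC(O[Si](CC)(CC)CC)=CC2 | intermediate
23 | 2,3-epoxide of 22 (oxirane oxygen on the ring B face anti to the axial ring A carbon) | C=C1C[C@H](O[Si](C)(C)C(C)(C)C)[C@H](Br)C(C)(C)[C@@]12CC[C@]3(O[Si](CC)(CC)CC)O[C@@H]3C2 | intermediate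
24 | (2R,6R,8R,9S)-8-bromo-9-(tert-butyldimethylsilyloxy)-7,7-dimethyl-11-methylidene-2-(triethylsilyloxy)spiro[5.5]undecan-3-one | C=C1C[C@H](O[Si](C)(C)C(C)(C)C)[C@H](Br)C(C)(C)[C@@]12CCC(=O)[C@H](O[Si](CC)(CC)CC)C2 | intermediate
25 | spiro-epoxide of 24 (oxirane at ring B C3, oxygen axial, cis to the CMe2 carbon and to the C2 triethylsilyloxy group) | C=C1C[C@H](O[Si](C)(C)C(C)(C)C)[C@H](Br)C(C)(C)[C@@]12CC[C@@]3(CO3)[C@H](O[Si](CC)(CC)CC)C2 | intermediate
26 | epoxy alcohol (25 with free C2 hydroxyl) | C=C1C[C@H](O[Si](C)(C)C(C)(C)C)[C@H](Br)C(C)(C)[C@@]12CC[C@@]3(CO3)[C@H](O)C2 | intermediate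
27 | α-keto spiro-epoxide (C2 ketone, C3 spiro-oxirane with oxygen cis to the CMe2 carbon) | C=C1C[C@H](O[Si](C)(C)C(C)(C)C)[C@H](Br)C(C)(C)[C@@]12CC[C@@]3(CO3)C(=O)C2 | intermediate
28 | (3S,6R,8R,9S)-8-bromo-9-(tert-butyldimethylsilyloxy)-3-(chloromethyl)-3-hydroxy-7,7-dimethyl-11-methylidenespiro[5.5]undecan-2-one | C=C1C[C@H](O[Si](C)(C)C(C)(C)C)[C@H](Br)C(C)(C)[C@@]12CC[C@@](O)(CCl)C(=O)C2 | intermediate
29 | (3S,6R,8R,9S)-8-bromo-3-(chloromethyl)-3,9-dihydroxy-7,7-dimethyl-11-methylidenespiro[5.5]undecan-2-one (CNP0273087.1) | C=C1C[C@H](O)[C@H](Br)C(C)(C)[C@@]12CC[C@@](O)(CCl)C(=O)C2 | target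

Total step count: 18
Longest linear sequence: 18 steps (from 1 to 29)

Steps most likely to fail

Step 10. The open-chain radical may take hydrogen from the silane before it closes, the silyl radical may strip the secondary bromine once the iodide is consumed, or attack may drift to the alkyne terminus. The fallback sets out from 18 and returns at 19. The ring is closed as an iodine-atom-transfer chain with no hydrogen donor present (Et3B, air, benzene, rt). Such a chain can only end by iodine transfer to the cyclised vinyl radical and should give the exocyclic vinyl iodide F1 as an E/Z mixture. The vinylic iodine is then replaced by hydrogen with Pd(OAc)2, PPh3, HCO2H and Et3N in DMF at 50 °C, conditions under which a secondary alkyl bromide does not add to palladium, to give 19.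

Step 1. Under acid and heat the prenyl enol ether may ionise, which gives a net 1,3-shift to the linear prenyl aldehyde. The ketal may also exchange with prenol, or the rearrangement between two fully substituted carbons may stall. The fallback sets out from 1 and returns at 5. Pinnick oxidation (NaClO2, NaH2PO4, 2-methylbut-2-ene) gives 1,4-dioxaspiro[4.5]decane-8-carboxylic acid F2, which is esterified with 2 (EDC, DMAP) to the prenyl ester F3. LiN(i-Pr)2 and Me3SiCl in THF at −78 °C give the silyl ketene acetal F4. On warming to reflux this undergoes Ireland–Claisen rearrangement to the trimethylsilyl ester F5, and aqueous work-up gives the quaternary acid F6. LiAlH4 reduces the acid to the neopentyl alcohol F7, and Dess–Martin oxidation returns to 5.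

Step 12. The chiral amide may discriminate poorly between the two α-methylene groups, or with the opposite sense, so that the regioisomeric enol ether and finally the epimer at the spiro carbon are carried along. The fallback sets out from 20 and returns at 24. L-Proline-catalysed α-aminoxylation with nitrosobenzene in DMSO gives the α-(phenylaminooxy) ketone F8. The catalyst fixes the (R) configuration at the oxygenated carbon, and attack anti to the axial ring A carbon then selects the required methylene. Cleavage of the N–O bond (Zn, AcOH, THF, 0 °C) gives the α-hydroxy ketone F9, and Et3SiOTf with 2,6-lutidine gives 24.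

Further compounds
F1 | step 10 | ethylene ketal of (8R,9S)-8-bromo-9-(tert-butyldimethylsilyloxy)-11-(iodomethylidene)-7,7-dimethylspiro[5.5]undecan-3-one (E/Z mixture) | IC=C1C[C@H](O[Si](C)(C)C(C)(C)C)[C@H](Br)C(C)(C)C12CCC3(OCCO3)CC2
F2 | step 1 | 1,4-dioxaspiro[4.5]decane-8-carboxylic acid | OC(=O)C1CCC2(CC1)OCCO2
F3 | step 1 | 3-methylbut-2-enyl 1,4-dioxaspiro[4.5]decane-8-carboxylate | CC(C)=CCOC(=O)C1CCC2(CC1)OCCO2
F4 | step 1 | trimethylsilyl ketene acetal of F3 | CC(C)=CCOC(O[Si](C)(C)C)=C1CCC2(CC1)OCCO2
F5 | step 1 | trimethylsilyl 8-(2-methylbut-3-en-2-yl)-1,4-dioxaspiro[4.5]decane-8-carboxylate | C=CC(C)(C)C1(C(=O)O[Si](C)(C)C)CCC2(CC1)OCCO2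
F6 | step 1 | 8-(2-methylbut-3-en-2-yl)-1,4-dioxaspiro[4.5]decane-8-carboxylic acid | C=CC(C)(C)C1(C(=O)O)CCC2(CC1)OCCO2
F7 | step 1 | [8-(2-methylbut-3-en-2-yl)-1,4-dioxaspiro[4.5]decan-8-yl]methanol | C=CC(C)(C)C1(CO)CCC2(CC1)OCCO2
F8 | step 12 | (2R,6R,8R,9S)-8-bromo-9-(tert-butyldimethylsilyloxy)-7,7-dimethyl-11-methylidene-2-(phenylaminooxy)spiro[5.5]undecan-3-one | C=C1C[C@H](O[Si](C)(C)C(C)(C)C)[C@H](Br)C(C)(C)[C@@]12CCC(=O)[C@H](ONc3ccccc3)C2
F9 | step 12 | (2R,6R,8R,9S)-8-bromo-9-(tert-butyldimethylsilyloxy)-2-hydroxy-7,7-dimethyl-11-methylidenespiro[5.5]undecan-3-one | C=C1C[C@H](O[Si](C)(C)C(C)(C)C)[C@H](Br)C(C)(C)[C@@]12CCC(=O)[C@H](O)C2
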